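**Strategy.** Ring B is read as a masked 2,3-trans-disubstituted cyclopentanone: Cb (the carbinol carbon) is the old carbonyl carbon, Cc (the CH holding the CH2 bridge to ring A) its α-carbon and Ca (the CH holding isopropenyl) its β-carbon. The Ca–isopropenyl and Cc–CH2 bonds are therefore cut together. In one flask CuBr·SMe2 with a chiral diphosphine adds isopropenylmagnesium bromide to cyclopent-2-enone (Ca–C bond, Ca configuration) and the regiodefined magnesium enolate is benzylated anti to the new group (Cc–CH2 bond). The electrophile is a tris-MOM methylphloroglucinol benzyl bromide that already carries ring A as an arene; bromine on its only ring CH blocks self-alkylation and later directs lithiation.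

Key step: step 7

Remark: the sense of induction of the two chiral ligands (steps 7 and 12) cannot be predicted with certainty; both antipodes of each are commercial, and the antipode that gives the configuration drawn is to be fixed in a first run.
Remark: 21 and 22 are drawn as single enol tautomers; the descriptor of the ring A quaternary carbon refers to the tautomer drawn.

**Step 1**
Reactants: 1 2,4,6-trihydroxytoluene
Product: 3 2,4,6-trihydroxy-3-methylbenzaldehyde, via aryl iminium chloride 2 (not isolated)
Conditions: POCl3, DMF, EtOAc, 0 °C → rt; then H2O, 50 °C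
Reagents that add atoms: N,N-dimethylformamide CN(C)C=O; water O
Why: Vilsmeier–Haack formylation, in which the chloroiminium reagent attacks one of the two equivalent free ring carbons of the electron-rich triol, the iminium group of 2 deactivates the ring against a second attack, and water then releases the aldehyde.

**Step 2**
Reactants: 3 2,4,6-trihydroxy-3-methylbenzaldehyde
Product: 4 2,4,6-tris(methoxymethoxy)-3-methylbenzaldehyde
Conditions: NaH, MOMCl, DMF, 0 °C → rt
Reagents that add atoms: chloromethyl methyl ether COCCl
Why: Threefold Williamson etherification of the phenoxides by a hard electrophile, with NaH chosen because the hydroxyl groups hydrogen-bonded to the formyl group react sluggishly under amine bases; the acetals are inert to the organometallic steps and stabilise the aryllithium of step 10.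

**Step 3**
Reactants: 4 2,4,6-tris(methoxymethoxy)-3-methylbenzaldehyde
Product: 5 3-bromo-2,4,6-tris(methoxymethoxy)-5-methylbenzaldehyde
Conditions: NBS, MeCN, 0 °C → rt, dark
Reagents that add atoms: N-bromosuccinimide O=C1CCC(=O)N1Br
Why: Electrophilic aromatic bromination at the only ring CH, which is activated by three alkoxy groups; the halogen removes the one nucleophilic ring position through which the later benzylic bromide could alkylate itself and fixes the site of metalation.

**Step 4**
Reactants: 5 3-bromo-2,4,6-tris(methoxymethoxy)-5-methylbenzaldehyde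
Product: 6 [3-bromo-2,4,6-tris(methoxymethoxy)-5-methylphenyl]methanol
Conditions: NaBH4, MeOH/THF, 0 °C
Reagents that add atoms: none
Why: Borohydride reduction of the aldehyde, to which the acetals and the aryl bromide are inert.

**Step 5**
Reactants: 6 [3-bromo-2,4,6-tris(methoxymethoxy)-5-methylphenyl]methanol
Product: 7 1-bromo-3-(bromomethyl)-2,4,6-tris(methoxymethoxy)-5-methylbenzene
Conditions: CBr4, PPh3, K2CO3 (solid), CH2Cl2, −20 → 0 °C; filtered through basic Al2O3 and used at once
Reagents that add atoms: carbon tetrabromide BrC(Br)(Br)Br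
Why: Appel reaction under neutral, buffered conditions that spare the MOM acetals; because the ring is fully substituted the activated halide has no Friedel–Crafts path to oligomers, and it is carried on without storage.

**Step 6**
Reactants: 8 2-bromopropene
Product: 9 isopropenylmagnesium bromide
Conditions: Mg, BrCH2CH2Br (cat.), 2-MeTHF, 40 °C; titrated
Reagents that add atoms: magnesium [Mg]
Why: Grignard formation by insertion of magnesium into the vinylic C–Br bond, in an ether that can be dosed into the medium of step 7.

**Step 7**
Reactants: 10 cyclopent-2-en-1-one; 9 isopropenylmagnesium bromide; 7 1-bromo-3-(bromomethyl)-2,4,6-tris(methoxymethoxy)-5-methylbenzene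
Product: 12 (2S,3R)-2-{[3-bromo-2,4,6-tris(methoxymethoxy)-5-methylphenyl]methyl}-3-(prop-1-en-2-yl)cyclopentan-1-one, via magnesium enolate 11 (not isolated)
Conditions: CuBr·SMe2 (5 mol %), (R)-1-[(S)-2-(diphenylphosphino)ferrocenyl]ethyldicyclohexylphosphine or its mirror image (6 mol %), t-BuOMe, −78 °C, 9 added slowly to a slight excess of 10; then DMPU, 7 (limiting), −78 → −20 °C; aq. NH4Cl
Reagents that add atoms: none
Why: The Grignard reagent transmetalates to the CuBr–diphosphine complex, which transfers the isopropenyl group to the enone β-carbon from one enantioface and releases the bromomagnesium enolate 11, whose double bond lies only between Cb and Cc; 11 then attacks the benzylic carbon of 7 with loss of bromide. The closest known reaction type is the copper-catalysed enantioselective conjugate addition of Grignard reagents to cyclic enones with alkylation of the enolate in the same flask, a three-component coupling of the prostaglandin kind. No ring is closed. Ca is set by the ligand, and Cc by the substrate, since the electrophile approaches the enolate face anti to the isopropenyl group and the 2,3-trans ketone is also the more stable epimer. The step needs 1,4- over 1,2-addition (copper catalysis at −78 °C), C-alkylation before any enolate equilibration (a very reactive benzylic bromide, DMPU, and enolate in excess over 7 with no free Grignard reagent left) and an untouched aryl bromide (the low temperature).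

**Step 8**
Reactants: 12 (2S,3R)-2-{[3-bromo-2,4,6-tris(methoxymethoxy)-5-methylphenyl]methyl}-3-(prop-1-en-2-yl)cyclopentan-1-one
Product: 13 (1R,2S,3R)-2-{[3-bromo-2,4,6-tris(methoxymethoxy)-5-methylphenyl]methyl}-1-methyl-3-(prop-1-en-2-yl)cyclopentan-1-ol
Conditions: MeMgBr, CeCl3 (anhydrous), THF, −78 °C; aq. NH4Cl
Reagents that add atoms: methylmagnesium bromide C[Mg]Br
Why: 1,2-Addition of the weakly basic methylcerium reagent, which does not enolise the epimerisable Cc; methyl should enter the carbonyl face anti to the adjacent bulky arylmethyl arm, leaving the hydroxyl cis to that arm as required for (R)-Cb, and a minor Cb epimer would be removed by chromatography.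

**Step 9**
Reactants: 14 (S)-2-methylbutanoic acid
Product: 15 (2S)-N-methoxy-N,2-dimethylbutanamide
Conditions: MeNHOMe·HCl, EDC·HCl, HOBt, N-methylmorpholine, CH2Cl2, 0 °C → rt
Reagents that add atoms: N,O-dimethylhydroxylamine hydrochloride CNOC.Cl
Why: Carbodiimide amide coupling (Weinreb amide formation) under HOBt, conditions under which a simple α-branched alkanoic acid keeps its (S) centre.

**Step 10**
Reactants: 13 (1R,2S,3R)-2-{[3-bromo-2,4,6-tris(methoxymethoxy)-5-methylphenyl]methyl}-1-methyl-3-(prop-1-en-2-yl)cyclopentan-1-ol; 15 (2S)-N-methoxy-N,2-dimethylbutanamide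
Product: 19 (2S)-1-[3-{[(1S,2R,5R)-2-hydroxy-2-methyl-5-(prop-1-en-2-yl)cyclopentyl]methyl}-2,4,6-tris(methoxymethoxy)-5-methylphenyl]-2-methylbutan-1-one, via lithium alkoxide 16 (not isolated), via aryllithium alkoxide 17 (not isolated), via lithium hemiaminal 18 (not isolated)
Conditions: MeLi (1.05 equiv), THF, −78 °C; t-BuLi (2.1 equiv), −78 °C; 15, −78 → 0 °C; aq. NH4Cl
Reagents that add atoms: none
Why: Bromine–lithium exchange followed by Weinreb ketone synthesis, in which the hydroxyl is first converted to alkoxide 16 so that aryllithium 17, formed exactly at the former C–Br carbon and stabilised by its two flanking MOM ethers, is not protonated, and the chelated adduct 18 survives until the quench, which prevents a second addition and keeps the (S) α-centre away from base.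

**Step 11**
Reactants: 19 (2S)-1-[3-{[(1S,2R,5R)-2-hydroxy-2-methyl-5-(prop-1-en-2-yl)cyclopentyl]methyl}-2,4,6-tris(methoxymethoxy)-5-methylphenyl]-2-methylbutan-1-one
Product: 21 (2S)-1-[2,4,6-trihydroxy-3-{[(1S,2R,5R)-2-hydroxy-2-methyl-5-(prop-1-en-2-yl)cyclopentyl]methyl}-5-methylphenyl]-2-methylbutan-1-one, via tetrakis-trimethylsilyl ether 20 (not isolated)
Conditions: TMSOTf, 2,2′-bipyridyl, MeCN, 0 °C → rt; then K2CO3, MeOH, 0 °C; pH 5 phosphate buffer
Reagents that add atoms: none
Why: Silyl-triflate-mediated cleavage of the aryl MOM ethers buffered by 2,2′-bipyridyl, which traps the methoxymethyl cation, so that no Brønsted acid meets the ionisable tertiary carbinol Cb or the isopropenyl group; the aryl and carbinol trimethylsilyl ethers of 20 are then solvolysed by K2CO3 in methanol.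

**Step 12**
Reactants: 21 (2S)-1-[2,4,6-trihydroxy-3-{[(1S,2R,5R)-2-hydroxy-2-methyl-5-(prop-1-en-2-yl)cyclopentyl]methyl}-5-methylphenyl]-2-methylbutan-1-one
Product: 22 (6R)-3,5-dihydroxy-4-{[(1S,2R,5R)-2-hydroxy-2-methyl-5-(prop-1-en-2-yl)cyclopentyl]methyl}-6-methyl-2-[(2S)-2-methylbutanoyl]-6-(3-methylbut-2-en-1-yl)cyclohexa-2,4-dien-1-one
Conditions: prenyl acetate (1.05 equiv), Pd2(dba)3 (2.5 mol %; dba = dibenzylideneacetone), trans-N,N′-bis[2-(diphenylphosphino)benzoyl]cyclohexane-1,2-diamine (7.5 mol %, the antipode that gives the configuration drawn), Et3N, degassed THF, 0 °C → rt; pH 5 buffer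
Reagents that add atoms: 3-methylbut-2-en-1-yl acetate CC(C)=CCOC(C)=O
Why: Proposed new method: zerovalent palladium from Pd2(dba)3 ionises prenyl acetate to a cationic 1,1-dimethylallyl complex held in the chiral pocket of the diamide bisphosphine, and the triethylammonium salt of the acidic phloroglucinol 21, a soft stabilised carbon nucleophile of the 1,3-dicarbonyl kind, should attack its unsubstituted terminus through the methyl-bearing ring A carbon (less hindered than the carbon carrying the ring B arm, while the acyl-bearing carbon is deactivated), which breaks aromaticity and sets the quaternary centre under ligand control because the ring B centres are too remote to steer it, while any O-prenyl ether re-ionises under the catalyst and funnels to the C-alkylated product; the closest known reaction types are the asymmetric Tsuji–Trost allylic dearomatisation of 1-substituted 2-naphthols and the racemic Tsuji–Trost dearomative allylation of acylphloroglucinols.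

**Compound list**

1 | 2,4,6-trihydroxytoluene | Cc1c(O)cc(O)cc1O | starting material
2 | N-[(2,4,6-trihydroxy-3-methylphenyl)methylidene]-N-methylmethanaminium chloride (not isolated) | C[N+](C)=Cc1c(O)c(C)c(O)cc1O.[Cl-] | intermediate
3 | 2,4,6-trihydroxy-3-methylbenzaldehyde | O=Cc1c(O)c(C)c(O)cc1O | intermediate
4 | 2,4,6-tris(methoxymethoxy)-3-methylbenzaldehyde | O=Cc1c(OCOC)c(C)c(OCOC)cc1OCOC | intermediate
5 | 3-bromo-2,4,6-tris(methoxymethoxy)-5-methylbenzaldehyde | O=Cc1c(OCOC)c(C)c(OCOC)c(Br)c1OCOC | intermediate
6 | [3-bromo-2,4,6-tris(methoxymethoxy)-5-methylphenyl]methanol | OCc1c(OCOC)c(C)c(OCOC)c(Br)c1OCOC | intermediate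
7 | 1-bromo-3-(bromomethyl)-2,4,6-tris(methoxymethoxy)-5-methylbenzene | BrCc1c(OCOC)c(C)c(OCOC)c(Br)c1OCOC | intermediate
8 | 2-bromopropene | C=C(C)Br | starting material
9 | isopropenylmagnesium bromide | C=C(C)[Mg]Br | intermediate
10 | cyclopent-2-en-1-one | O=C1C=CCC1 | starting material
11 | bromomagnesium (3R)-3-(prop-1-en-2-yl)cyclopent-1-en-1-olate (not isolated) | C=C(C)[C@@H]1CCC(O[Mg]Br)=C1 | intermediate
12 | (2S,3R)-2-{[3-bromo-2,4,6-tris(methoxymethoxy)-5-methylphenyl]methyl}-3-(prop-1-en-2-yl)cyclopentan-1-one | C=C(C)[C@@H]1CCC(=O)[C@H]1Cc1c(OCOC)c(C)c(OCOC)c(Br)c1OCOC | intermediate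
13 | (1R,2S,3R)-2-{[3-bromo-2,4,6-tris(methoxymethoxy)-5-methylphenyl]methyl}-1-methyl-3-(prop-1-en-2-yl)cyclopentan-1-ol | C=C(C)[C@@H]1CC[C@@](C)(O)[C@H]1Cc1c(OCOC)c(C)c(OCOC)c(Br)c1OCOC | intermediate
14 | (S)-2-methylbutanoic acid | CC[C@H](C)C(=O)O | starting material
15 | (2S)-N-methoxy-N,2-dimethylbutanamide | CC[C@H](C)C(=O)N(C)OC | intermediate
16 | lithium alkoxide of 13 (not isolated) | C=C(C)[C@@H]1CC[C@@](C)(O[Li])[C@H]1Cc1c(OCOC)c(C)c(OCOC)c(Br)c1OCOC | intermediate
17 | aryllithium alkoxide, lithium in place of the aryl bromine of 16 (not isolated) | C=C(C)[C@@H]1CC[C@@](C)(O[Li])[C@H]1Cc1c(OCOC)c(C)c(OCOC)c([Li])c1OCOC | intermediate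
18 | lithium hemiaminal adduct of 17 and 15, mixture at the new carbon (not isolated) | C=C(C)[C@@H]1CC[C@@](C)(O[Li])[C@H]1Cc1c(OCOC)c(C)c(OCOC)c(C(O[Li])(N(C)OC)[C@@H](C)CC)c1OCOC | intermediate
19 | (2S)-1-[3-{[(1S,2R,5R)-2-hydroxy-2-methyl-5-(prop-1-en-2-yl)cyclopentyl]methyl}-2,4,6-tris(methoxymethoxy)-5-methylphenyl]-2-methylbutan-1-one | C=C(C)[C@@H]1CC[C@@](C)(O)[C@H]1Cc1c(OCOC)c(C)c(OCOC)c(C(=O)[C@@H](C)CC)c1OCOC | intermediate
20 | tetrakis-trimethylsilyl ether of 21, three aryl and one carbinol silyl ether (not isolated) | C=C(C)[C@@H]1CC[C@@](C)(O[Si](C)(C)C)[C@H]1Cc1c(O[Si](C)(C)C)c(C)c(O[Si](C)(C)C)c(C(=O)[C@@H](C)CC)c1O[Si](C)(C)C | intermediate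
21 | (2S)-1-[2,4,6-trihydroxy-3-{[(1S,2R,5R)-2-hydroxy-2-methyl-5-(prop-1-en-2-yl)cyclopentyl]methyl}-5-methylphenyl]-2-methylbutan-1-one | C=C(C)[C@@H]1CC[C@@](C)(O)[C@H]1Cc1c(O)c(C)c(O)c(C(=O)[C@@H](C)CC)c1O | intermediate
22 | (6R)-3,5-dihydroxy-4-{[(1S,2R,5R)-2-hydroxy-2-methyl-5-(prop-1-en-2-yl)cyclopentyl]methyl}-6-methyl-2-[(2S)-2-methylbutanoyl]-6-(3-methylbut-2-en-1-yl)cyclohexa-2,4-dien-1-one | C=C(C)[C@@H]1CC[C@@](C)(O)[C@H]1CC1=C(O)[C@@](C)(CC=C(C)C)C(=O)C(C(=O)[C@@H](C)CC)=C1O | target

**Totals.** Total step count: 12. Longest linear sequence: 10 steps (1, 2, 3, 4, 5, 7, 8, 10, 11, 12).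

**Steps most likely to fail**

Step 12 (proposed new method). The ligand may not control which face of ring A is alkylated. Attack may also occur through the ring carbon that carries the ring B arm, the branched 1,1-dimethylallyl terminus may be transferred, or a second prenylation may follow. The fallback uses known chemistry and sets out from 21. The phloroglucinol is deprotonated with NaOMe in MeOH at 0 °C and alkylated with prenyl bromide (1.05 equiv), the classical alkylative dearomatisation of 3-alkyl acylphloroglucinols. This should give 22 together with its epimer at the ring A quaternary carbon, the (6S)-dienone F1, from which 22 is separated by preparative HPLC. The route is rejoined at 22.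

Step 7. C-benzylation of the magnesium enolate may be slow relative to proton exchange, which would give regioisomeric or doubly alkylated ketones, or bromide 7 may be lost by ionisation before it is captured. The fallback sets out from 10, 9 and aldehyde 5. The conjugate addition is run as in step 7, but enolate 11 is intercepted at −78 °C by aldol addition to 5, a far better trap for magnesium enolates than a halide, to give the trans aldol adduct F2. This is dehydrated with NaOMe (cat.) in MeOH to the benzylidene ketone F3. The enone is reduced in the 1,4 sense with [(Ph3P)CuH]6 in moist toluene, which leaves the isopropenyl group and the aryl bromide alone. Brief treatment with DBU equilibrates Cc to the trans ketone, and the route is rejoined at 12.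

Step 10. Acyl transfer from the branched amide to the doubly ortho-substituted aryllithium may be incomplete, with the aryllithium protonated by the amide α-CH instead. The fallback sets out from 13 and passes through 17 as before. Amide 15 is reduced with LiAlH4 in Et2O at −40 °C to (S)-2-methylbutanal F4, used as a dried solution. Aryllithium 17 is added to F4 to give the benzylic carbinol F5 as a mixture at the new carbinol carbon. Dess–Martin periodinane with NaHCO3 in CH2Cl2 at 0 °C oxidises only the secondary alcohol, and the route is rejoined at 19.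

**Further compounds**

F1 | step 12 | (6S)-3,5-dihydroxy-4-{[(1S,2R,5R)-2-hydroxy-2-methyl-5-(prop-1-en-2-yl)cyclopentyl]methyl}-6-methyl-2-[(2S)-2-methylbutanoyl]-6-(3-methylbut-2-en-1-yl)cyclohexa-2,4-dien-1-one | C=C(C)[C@@H]1CC[C@@](C)(O)[C@H]1CC1=C(O)[C@](C)(CC=C(C)C)C(=O)C(C(=O)[C@@H](C)CC)=C1O
F2 | step 7 | 2,3-trans-2-{[3-bromo-2,4,6-tris(methoxymethoxy)-5-methylphenyl](hydroxy)methyl}-3-(prop-1-en-2-yl)cyclopentan-1-one, Ca as in 12, carbinol epimers | C=C(C)[C@@H]1CCC(=O)[C@H]1C(O)c2c(OCOC)c(C)c(OCOC)c(Br)c2OCOC
F3 | step 7 | (2E,3S)-2-{[3-bromo-2,4,6-tris(methoxymethoxy)-5-methylphenyl]methylidene}-3-(prop-1-en-2-yl)cyclopentan-1-one, same spatial arrangement at Ca as in 12 | C=C(C)[C@@H]1CCC(=O)/C1=C/c2c(OCOC)c(C)c(OCOC)c(Br)c2OCOC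
F4 | step 10 | (S)-2-methylbutanal | CC[C@H](C)C=O
F5 | step 10 | (2S)-1-[3-{[(1S,2R,5R)-2-hydroxy-2-methyl-5-(prop-1-en-2-yl)cyclopentyl]methyl}-2,4,6-tris(methoxymethoxy)-5-methylphenyl]-2-methylbutan-1-ol, carbinol epimers | C=C(C)[C@@H]1CC[C@@](C)(O)[C@H]1Cc1c(OCOC)c(C)c(OCOC)c(C(O)[C@@H](C)CC)c1OCOC
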